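## Retrosynthetic overview

Ring labels: A is the dihydrobenzofuran bearing the styryl group, B the central one, C the terminal one bearing the 3,5-dihydroxyphenyl. The target SMILES reads as A (2R,3R), B (2S,3S), C (2R,3R), each ring 2,3-trans.

1. Ring B closes last: fluoride unmasks pivalate 28, the p-quinone methide forms, and the ortho phenoxide adds to it (5-exo intramolecular oxa-Michael) with global desilylation.
2. 28 comes from joining ring-C boronate 18 and ring-A nitroalkene 25 by Rh-catalysed asymmetric 1,4-arylation (sets C3 of ring B), then Nef and ArMgBr/PivCl.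
3. 18 and 25 are made in parallel from the same nitroalkene 4 by the same cycle: asymmetric arylation (C3), Nef, ArMgBr/PivCl, quinone-methide oxa-Michael (C2, trans).
4. All aryl units come from 5-bromoresorcinol, resorcinol and 4-bromophenol. Ring order: C and A in parallel, then B.

Assumption: the (S,S)-diene ligand is taken to deliver aryl to the Cβ Re face (steps 10, 16) and the (R,R)-ligand to the Si face (step 23); this is checked on adduct 13 and the ligand antipodes swapped if the sense is reversed.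

Abbreviations: TIPS = Si(i-Pr)3; Bpin = pinacolboronate; Piv = pivaloyl; DMDO = dimethyldioxirane.

## Route

**Step 1**
Reactants: 1, 5-bromoresorcinol
Product: 2, 2-bromo-4,6-dihydroxybenzaldehyde
Conditions: POCl3, DMF, MeCN, 0 °C → rt; then H2O, 50 °C
Reagents that add atoms: DMF, CN(C)C=O; water, O
Why: Vilsmeier–Haack formylation goes ortho/para to the two OH groups at the position next to Br, as orcinol gives orcylaldehyde.

**Step 2**
Reactants: 2
Product: 3, 2-bromo-4,6-bis(TIPSO)benzaldehyde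
Conditions: TIPSCl, imidazole, DMAP (cat.), DMF, rt
Reagents that add atoms: TIPSCl, CC(C)[Si](Cl)(C(C)C)C(C)C
Why: Phenol silylation; TIPS ethers survive the later base, Grignard and Pd/Rh steps and all leave with fluoride.

**Step 3**
Reactants: 3
Product: 4, (E)-1-bromo-2-(2-nitrovinyl)-3,5-bis(TIPSO)benzene
Conditions: MeNO2 (solvent), NH4OAc, 90 °C
Reagents that add atoms: nitromethane, C[N+](=O)[O-]
Why: Henry condensation with dehydration gives the conjugated E-nitroalkene.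

**Step 4**
Reactants: 3
Product: 5, 2-[2-bromo-4,6-bis(TIPSO)phenyl]-1,3-dioxolane
Conditions: ethylene glycol, p-TsOH (cat.), toluene, Dean–Stark, reflux
Reagents that add atoms: ethylene glycol, OCCO
Why: Acetalisation masks the aldehyde so it cannot undergo an intramolecular Henry reaction with the nitronate formed in step 16.

**Step 5**
Reactants: 5
Product: 6, 2-[2-(Bpin)-4,6-bis(TIPSO)phenyl]-1,3-dioxolane
Conditions: B2pin2, PdCl2(dppf), KOAc, dioxane, 90 °C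
Reagents that add atoms: B2pin2, CC1(C)OB(OC1(C)C)B1OC(C)(C)C(C)(C)O1
Why: Miyaura borylation of a mono-ortho-substituted aryl bromide.

**Step 6**
Reactants: 7, resorcinol
Product: 8, 1,3-bis(TIPSO)benzene
Conditions: TIPSCl, imidazole, DMF, rt
Reagents that add atoms: TIPSCl, CC(C)[Si](Cl)(C(C)C)C(C)C
Why: Phenol silylation.

**Step 7**
Reactants: 8
Product: 9, 2-[3,5-bis(TIPSO)phenyl]-4,4,5,5-tetramethyl-1,3,2-dioxaborolane
Conditions: B2pin2, [Ir(OMe)(cod)]2, dtbpy, MTBE, 80 °C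
Reagents that add atoms: B2pin2, CC1(C)OB(OC1(C)C)B1OC(C)(C)C(C)(C)O1
Why: Sterically controlled Ir-catalysed C–H borylation; C5 is the only C–H not ortho to a silyloxy group.

**Step 8**
Reactants: 10, 4-bromophenol
Product: 11, (4-bromophenoxy)triisopropylsilane
Conditions: TIPSCl, imidazole, DMF, rt
Reagents that add atoms: TIPSCl, CC(C)[Si](Cl)(C(C)C)C(C)C
Why: Phenol silylation; 11 supplies all three 4-hydroxyphenyl groups (as ArMgBr) and the styrene.

**Step 9**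
Reactants: 11
Product: 12, triisopropyl(4-vinylphenoxy)silane
Conditions: CH2=CHBF3K, PdCl2(dppf), Et3N, n-PrOH, 90 °C
Reagents that add atoms: potassium vinyltrifluoroborate, C=C[B-](F)(F)F.[K+]
Why: Suzuki–Miyaura (Molander) vinylation.

**Step 10**
Reactants: 4; 9 (2 equiv)
Product: 13, 1-bromo-2-[(1R)-1-[3,5-bis(TIPSO)phenyl]-2-nitroethyl]-3,5-bis(TIPSO)benzene
Conditions: [RhCl(C2H4)2]2 (3 mol %), (S,S)-Ph-bod* (7 mol %), KOH (0.2 equiv), dioxane/H2O 10:1, 60 °C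
Reagents that add atoms: none
Why: Hayashi–Miyaura Rh-catalysed asymmetric 1,4-arylation of the nitroalkene; catalyst-controlled Re-face delivery sets C3 of ring C as R, and this centre (β to nitro) cannot epimerise.

**Step 11**
Reactants: 13
Product: 14, (2R)-2-[2-bromo-4,6-bis(TIPSO)phenyl]-2-[3,5-bis(TIPSO)phenyl]acetaldehyde
Conditions: t-BuOK, THF, −40 °C; then aq. TiCl3, NH4OAc (pH ≈ 6), THF/H2O, 0 °C; used crude at once
Reagents that add atoms: water, O
Why: Reductive Nef reaction (McMurry TiCl3) under buffered conditions; the aldehyde is not purified to limit enolisation at the diaryl carbon.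

**Step 12**
Reactants: 14; 11 (as its Grignard reagent)
Product: 15, (2R)-2-[2-bromo-4,6-bis(TIPSO)phenyl]-2-[3,5-bis(TIPSO)phenyl]-1-[4-(TIPSO)phenyl]ethyl pivalate (C1 epimers)
Conditions: 11, Mg, THF; add to 14, THF, −78 °C; then PivCl, DMAP, −78 → 0 °C
Reagents that add atoms: pivaloyl chloride, CC(C)(C)C(=O)Cl
Why: Fast Grignard 1,2-addition at −78 °C outruns enolisation and the alkoxide is trapped as a pivalate leaving group; the new carbinol centre is not controlled because it is erased in step 13.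

**Step 13**
Reactants: 15
Product: 16, (2R,3R)-4-bromo-3-(3,5-dihydroxyphenyl)-2-(4-hydroxyphenyl)-2,3-dihydro-1-benzofuran-6-ol
Conditions: TBAF (7 equiv), THF, 0 °C, 20 min; AcOH quench
Reagents that add atoms: none
Why: Desilylation gives the para-phenoxide, which expels pivalate (1,6-elimination) to a p-quinone methide; 5-exo-trig intramolecular oxa-Michael (1,6-conjugate) addition of the ortho phenoxide closes ring C, and reversible retro-Michael under phenoxide conditions funnels C2 to the trans (2R) isomer.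

**Step 14**
Reactants: 16
Product: 17, tetrakis-TIPS ether of 16
Conditions: TIPSCl, imidazole, DMF, rt
Reagents that add atoms: TIPSCl, CC(C)[Si](Cl)(C(C)C)C(C)C
Why: Re-silylation of the four phenols for the organometallic steps ahead.

**Step 15**
Reactants: 17
Product: 18, (2R,3R)-4-(Bpin)-6-(TIPSO)-3-[3,5-bis(TIPSO)phenyl]-2-[4-(TIPSO)phenyl]-2,3-dihydrobenzofuran
Conditions: B2pin2, Pd2(dba)3, XPhos, KOAc, dioxane, 100 °C
Reagents that add atoms: B2pin2, CC1(C)OB(OC1(C)C)B1OC(C)(C)C(C)(C)O1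
Why: Miyaura borylation with a bulky biaryl phosphine for the hindered bromide; no stereocentre is touched.

**Step 16**
Reactants: 4; 6 (2.5 equiv)
Product: 19, 2-[2-[(1R)-1-[2-bromo-4,6-bis(TIPSO)phenyl]-2-nitroethyl]-4,6-bis(TIPSO)phenyl]-1,3-dioxolane
Conditions: [RhCl(C2H4)2]2 (3 mol %), (S,S)-Ph-bod* (7 mol %), KOH (0.2 equiv), dioxane/H2O 10:1, 70 °C
Reagents that add atoms: none
Why: Same Hayashi–Miyaura arylation with Re-face delivery sets C3 of ring A as R; the aryl bromide is inert to Rh(I).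

**Step 17**
Reactants: 19
Product: 20, (2R)-2-[2-bromo-4,6-bis(TIPSO)phenyl]-2-[2-(1,3-dioxolan-2-yl)-3,5-bis(TIPSO)phenyl]acetaldehyde
Conditions: t-BuOK (1.05 equiv), THF, −78 °C; then DMDO (acetone), −78 → −20 °C; used crude
Reagents that add atoms: DMDO, CC1(C)OO1
Why: Oxidative Nef reaction of the nitronate under neutral conditions, so the acid-labile dioxolane survives (no alkene is present yet).

**Step 18**
Reactants: 20; 11 (as its Grignard reagent)
Product: 21, (2R)-2-[2-bromo-4,6-bis(TIPSO)phenyl]-2-[2-(1,3-dioxolan-2-yl)-3,5-bis(TIPSO)phenyl]-1-[4-(TIPSO)phenyl]ethyl pivalate (C1 epimers)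
Conditions: 11, Mg, THF; add to 20, THF, −78 °C; then PivCl, DMAP, −78 → 0 °C
Reagents that add atoms: pivaloyl chloride, CC(C)(C)C(=O)Cl
Why: Grignard addition and in-situ acylation as in step 12; acetal and aryl bromide are inert.

**Step 19**
Reactants: 21
Product: 22, 2-[(2R,3R)-4-bromo-6-hydroxy-2-(4-hydroxyphenyl)-2,3-dihydro-1-benzofuran-3-yl]-4,6-dihydroxybenzaldehyde
Conditions: TBAF (7 equiv), THF, 0 °C; then 10% aq. citric acid, THF, rt
Reagents that add atoms: water, O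
Why: Fluoride-triggered p-quinone methide formation and 5-exo intramolecular oxa-Michael addition close ring A trans (2R,3R); mild acid then hydrolyses the now very electron-rich aryl dioxolane.

**Step 20**
Reactants: 22
Product: 23, tetrakis-TIPS ether of 22
Conditions: TIPSOTf, 2,6-lutidine, CH2Cl2, 0 °C
Reagents that add atoms: TIPSOTf, CC(C)[Si](OS(=O)(=O)C(F)(F)F)(C(C)C)C(C)C
Why: The silyl triflate also silylates the hydrogen-bonded phenol ortho to the aldehyde.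

**Step 21**
Reactants: 23; 12
Product: 24, 2-[(2R,3R)-6-(TIPSO)-2-[4-(TIPSO)phenyl]-4-[(E)-4-(TIPSO)styryl]-2,3-dihydrobenzofuran-3-yl]-4,6-bis(TIPSO)benzaldehyde
Conditions: Pd2(dba)3, P(t-Bu)3·HBF4, Cy2NMe, dioxane, 90 °C
Reagents that add atoms: none
Why: Mizoroki–Heck reaction gives the E-stilbene; the bulky electron-rich phosphine handles the hindered, electron-rich bromide.

**Step 22**
Reactants: 24
Product: 25, the (E)-2-nitrovinyl analogue of 24 (CHO replaced by CH=CH–NO2)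
Conditions: MeNO2 (solvent), NH4OAc, 95 °C
Reagents that add atoms: nitromethane, C[N+](=O)[O-]
Why: Henry condensation gives the acceptor for the fragment union.

**Step 23**
Reactants: 25; 18 (1.5 equiv)
Product: 26, nitroalkane in which the ring-B arene carries (1S)-CH(CH2NO2)(ring-C aryl); rings A and C unchanged (2R,3R)
Conditions: [RhCl(C2H4)2]2 (5 mol %), (R,R)-Ph-bod* (11 mol %), KOH (0.2 equiv), dioxane/H2O 10:1, 80 °C
Reagents that add atoms: none
Why: Hayashi–Miyaura asymmetric 1,4-arylation joins the two halves; the antipodal ligand delivers aryl to the Si face and sets C3 of ring B as S, and the stilbene is not an acceptor.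

**Step 24**
Reactants: 26
Product: 27, the corresponding (S)-α,α-diaryl acetaldehyde (CH2NO2 replaced by CHO)
Conditions: t-BuOK, THF, −40 °C; then aq. TiCl3, NH4OAc (pH ≈ 6), THF/H2O, 0 °C; used crude
Reagents that add atoms: water, O
Why: Reductive Nef reaction, which leaves the electron-rich stilbene untouched (an oxidative Nef would not).

**Step 25**
Reactants: 27; 11 (as its Grignard reagent)
Product: 28, pivalate of the 1-[4-(TIPSO)phenyl] carbinol (carbinol epimers; C3 of ring B is S)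
Conditions: 11, Mg, THF; add to 27, THF, −78 °C; then PivCl, DMAP, −78 → 0 °C
Reagents that add atoms: pivaloyl chloride, CC(C)(C)C(=O)Cl
Why: Grignard addition and in-situ acylation; the aldehyde is the only electrophile present.

**Step 26**
Reactants: 28
Product: 29, Miyabenol A
Conditions: TBAF (15 equiv), THF, 0 °C → rt; AcOH quench; reversed-phase HPLC
Reagents that add atoms: none
Why: Global desilylation, 1,6-elimination of pivalate to the p-quinone methide and 5-exo intramolecular oxa-Michael addition of the ring-B ortho phenoxide close the last ring trans to C3 (2S,3S); rings A and C re-close to their trans forms if they open reversibly.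

## Compound list

1 | 5-bromoresorcinol | Oc1cc(O)cc(Br)c1 | starting material
2 | 2-bromo-4,6-dihydroxybenzaldehyde | O=Cc1c(Br)cc(O)cc1O | intermediate
3 | 2-bromo-4,6-bis(TIPSO)benzaldehyde | O=Cc1c(Br)cc(O[Si](C(C)C)(C(C)C)C(C)C)cc1O[Si](C(C)C)(C(C)C)C(C)C | intermediate
4 | (E)-1-bromo-2-(2-nitrovinyl)-3,5-bis(TIPSO)benzene | O=[N+]([O-])/C=C/c1c(Br)cc(O[Si](C(C)C)(C(C)C)C(C)C)cc1O[Si](C(C)C)(C(C)C)C(C)C | intermediate
5 | 2-[2-bromo-4,6-bis(TIPSO)phenyl]-1,3-dioxolane | Brc1cc(O[Si](C(C)C)(C(C)C)C(C)C)cc(O[Si](C(C)C)(C(C)C)C(C)C)c1C1OCCO1 | intermediate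
6 | 2-[2-(Bpin)-4,6-bis(TIPSO)phenyl]-1,3-dioxolane | CC1(C)OB(OC1(C)C)c1cc(O[Si](C(C)C)(C(C)C)C(C)C)cc(O[Si](C(C)C)(C(C)C)C(C)C)c1C1OCCO1 | intermediate
7 | resorcinol | Oc1cccc(O)c1 | starting material
8 | 1,3-bis(TIPSO)benzene | CC(C)[Si](C(C)C)(C(C)C)Oc1cccc(O[Si](C(C)C)(C(C)C)C(C)C)c1 | intermediate
9 | 3,5-bis(TIPSO)phenyl-Bpin | CC1(C)OB(OC1(C)C)c1cc(O[Si](C(C)C)(C(C)C)C(C)C)cc(O[Si](C(C)C)(C(C)C)C(C)C)c1 | intermediate
10 | 4-bromophenol | Oc1ccc(Br)cc1 | starting material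
11 | (4-bromophenoxy)triisopropylsilane | CC(C)[Si](C(C)C)(C(C)C)Oc1ccc(Br)cc1 | intermediate
12 | triisopropyl(4-vinylphenoxy)silane | C=Cc1ccc(O[Si](C(C)C)(C(C)C)C(C)C)cc1 | intermediate
13 | (1R)-nitroalkane, ring-C precursor | O=[N+]([O-])C[C@@H](c1c(Br)cc(O[Si](C(C)C)(C(C)C)C(C)C)cc1O[Si](C(C)C)(C(C)C)C(C)C)c1cc(O[Si](C(C)C)(C(C)C)C(C)C)cc(O[Si](C(C)C)(C(C)C)C(C)C)c1 | intermediate
14 | (2R)-diaryl acetaldehyde, ring-C precursor | O=C[C@@H](c1c(Br)cc(O[Si](C(C)C)(C(C)C)C(C)C)cc1O[Si](C(C)C)(C(C)C)C(C)C)c1cc(O[Si](C(C)C)(C(C)C)C(C)C)cc(O[Si](C(C)C)(C(C)C)C(C)C)c1 | intermediate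
15 | (2R)-pivalate, ring-C precursor (C1 epimers) | CC(C)(C)C(=O)OC(c1ccc(O[Si](C(C)C)(C(C)C)C(C)C)cc1)[C@@H](c1c(Br)cc(O[Si](C(C)C)(C(C)C)C(C)C)cc1O[Si](C(C)C)(C(C)C)C(C)C)c1cc(O[Si](C(C)C)(C(C)C)C(C)C)cc(O[Si](C(C)C)(C(C)C)C(C)C)c1 | intermediate
16 | (2R,3R)-4-bromo-3-(3,5-dihydroxyphenyl)-2-(4-hydroxyphenyl)-2,3-dihydrobenzofuran-6-ol | Brc1cc(O)cc2c1[C@@H](c1cc(O)cc(O)c1)[C@H](c1ccc(O)cc1)O2 | intermediate
17 | tetrakis-TIPS ether of 16 | Brc1cc(O[Si](C(C)C)(C(C)C)C(C)C)cc2c1[C@@H](c1cc(O[Si](C(C)C)(C(C)C)C(C)C)cc(O[Si](C(C)C)(C(C)C)C(C)C)c1)[C@H](c1ccc(O[Si](C(C)C)(C(C)C)C(C)C)cc1)O2 | intermediate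
18 | ring-C boronate (2R,3R) | CC1(C)OB(OC1(C)C)c1cc(O[Si](C(C)C)(C(C)C)C(C)C)cc2c1[C@@H](c1cc(O[Si](C(C)C)(C(C)C)C(C)C)cc(O[Si](C(C)C)(C(C)C)C(C)C)c1)[C@H](c1ccc(O[Si](C(C)C)(C(C)C)C(C)C)cc1)O2 | intermediate
19 | (1R)-nitroalkane, ring-A precursor | O=[N+]([O-])C[C@@H](c1c(Br)cc(O[Si](C(C)C)(C(C)C)C(C)C)cc1O[Si](C(C)C)(C(C)C)C(C)C)c1cc(O[Si](C(C)C)(C(C)C)C(C)C)cc(O[Si](C(C)C)(C(C)C)C(C)C)c1C1OCCO1 | intermediate
20 | (2R)-diaryl acetaldehyde, ring-A precursor | O=C[C@@H](c1c(Br)cc(O[Si](C(C)C)(C(C)C)C(C)C)cc1O[Si](C(C)C)(C(C)C)C(C)C)c1cc(O[Si](C(C)C)(C(C)C)C(C)C)cc(O[Si](C(C)C)(C(C)C)C(C)C)c1C1OCCO1 | intermediate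
21 | (2R)-pivalate, ring-A precursor (C1 epimers) | CC(C)(C)C(=O)OC(c1ccc(O[Si](C(C)C)(C(C)C)C(C)C)cc1)[C@@H](c1c(Br)cc(O[Si](C(C)C)(C(C)C)C(C)C)cc1O[Si](C(C)C)(C(C)C)C(C)C)c1cc(O[Si](C(C)C)(C(C)C)C(C)C)cc(O[Si](C(C)C)(C(C)C)C(C)C)c1C1OCCO1 | intermediate
22 | 2-[(2R,3R)-4-bromo-6-hydroxy-2-(4-hydroxyphenyl)-2,3-dihydrobenzofuran-3-yl]-4,6-dihydroxybenzaldehyde | Brc1cc(O)cc2c1[C@@H](c1cc(O)cc(O)c1C=O)[C@H](c1ccc(O)cc1)O2 | intermediate
23 | tetrakis-TIPS ether of 22 | Brc1cc(O[Si](C(C)C)(C(C)C)C(C)C)cc2c1[C@@H](c1cc(O[Si](C(C)C)(C(C)C)C(C)C)cc(O[Si](C(C)C)(C(C)C)C(C)C)c1C=O)[C@H](c1ccc(O[Si](C(C)C)(C(C)C)C(C)C)cc1)O2 | intermediate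
24 | ring-A stilbene aldehyde (2R,3R) | CC(C)[Si](C(C)C)(C(C)C)Oc1ccc(/C=C/c2cc(O[Si](C(C)C)(C(C)C)C(C)C)cc3c2[C@@H](c2cc(O[Si](C(C)C)(C(C)C)C(C)C)cc(O[Si](C(C)C)(C(C)C)C(C)C)c2C=O)[C@H](c2ccc(O[Si](C(C)C)(C(C)C)C(C)C)cc2)O3)cc1 | intermediate
25 | ring-A nitroalkene (2R,3R) | CC(C)[Si](C(C)C)(C(C)C)Oc1ccc(/C=C/c2cc(O[Si](C(C)C)(C(C)C)C(C)C)cc3c2[C@@H](c2cc(O[Si](C(C)C)(C(C)C)C(C)C)cc(O[Si](C(C)C)(C(C)C)C(C)C)c2/C=C/[N+](=O)[O-])[C@H](c2ccc(O[Si](C(C)C)(C(C)C)C(C)C)cc2)O3)cc1 | intermediate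
26 | union nitroalkane (new centre S) | CC(C)[Si](C(C)C)(C(C)C)Oc1ccc(/C=C/c2cc(O[Si](C(C)C)(C(C)C)C(C)C)cc3c2[C@@H](c2cc(O[Si](C(C)C)(C(C)C)C(C)C)cc(O[Si](C(C)C)(C(C)C)C(C)C)c2[C@@H](C[N+](=O)[O-])c2cc(O[Si](C(C)C)(C(C)C)C(C)C)cc4c2[C@@H](c2cc(O[Si](C(C)C)(C(C)C)C(C)C)cc(O[Si](C(C)C)(C(C)C)C(C)C)c2)[C@H](c2ccc(O[Si](C(C)C)(C(C)C)C(C)C)cc2)O4)[C@H](c2ccc(O[Si](C(C)C)(C(C)C)C(C)C)cc2)O3)cc1 | intermediate
27 | union aldehyde (S) | CC(C)[Si](C(C)C)(C(C)C)Oc1ccc(/C=C/c2cc(O[Si](C(C)C)(C(C)C)C(C)C)cc3c2[C@@H](c2cc(O[Si](C(C)C)(C(C)C)C(C)C)cc(O[Si](C(C)C)(C(C)C)C(C)C)c2[C@@H](C=O)c2cc(O[Si](C(C)C)(C(C)C)C(C)C)cc4c2[C@@H](c2cc(O[Si](C(C)C)(C(C)C)C(C)C)cc(O[Si](C(C)C)(C(C)C)C(C)C)c2)[C@H](c2ccc(O[Si](C(C)C)(C(C)C)C(C)C)cc2)O4)[C@H](c2ccc(O[Si](C(C)C)(C(C)C)C(C)C)cc2)O3)cc1 | intermediate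
28 | ring-B pivalate (carbinol epimers) | CC(C)[Si](C(C)C)(C(C)C)Oc1ccc(/C=C/c2cc(O[Si](C(C)C)(C(C)C)C(C)C)cc3c2[C@@H](c2cc(O[Si](C(C)C)(C(C)C)C(C)C)cc(O[Si](C(C)C)(C(C)C)C(C)C)c2[C@@H](C(OC(=O)C(C)(C)C)c2ccc(O[Si](C(C)C)(C(C)C)C(C)C)cc2)c2cc(O[Si](C(C)C)(C(C)C)C(C)C)cc4c2[C@@H](c2cc(O[Si](C(C)C)(C(C)C)C(C)C)cc(O[Si](C(C)C)(C(C)C)C(C)C)c2)[C@H](c2ccc(O[Si](C(C)C)(C(C)C)C(C)C)cc2)O4)[C@H](c2ccc(O[Si](C(C)C)(C(C)C)C(C)C)cc2)O3)cc1 | intermediate
29 | Miyabenol A | Oc1ccc(/C=C/c2cc(O)cc3c2[C@@H](c2cc(O)cc4c2[C@H](c2cc(O)cc5c2[C@@H](c2cc(O)cc(O)c2)[C@H](c2ccc(O)cc2)O5)[C@@H](c2ccc(O)cc2)O4)[C@H](c2ccc(O)cc2)O3)cc1 | target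

## Summary

Total steps: 26.
Longest linear sequence: 15 (steps 1, 2, 4, 5, 16–26), which is 58% of the total; the ring-C branch (steps 1–3, 10–15) and the reagent branches (6–9) run in parallel.

Three steps most likely to fail:

1. **Step 23 (also 16): Rh-catalysed arylation at a very congested carbon.** The di-ortho-substituted nitrostyrene and ortho-substituted boronate may give protodeboronation, no reaction, or a mismatch with the existing centres.
   Fallback: form the bond by 1,2-addition instead. Lithiate bromide 17 and add it to aldehyde 24, oxidise to the diaryl ketone, and homologate by Corey–Chaykovsky epoxidation and Meinwald rearrangement to aldehyde 27 as its epimerisable C3 epimers, which are diastereomers here. Set C3 by equilibration/separation or the reduction in fallback 2.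

2. **Step 24 (also 11, 17, with the following Grignard steps): racemisation of the α,α-diaryl acetaldehyde.** The aldehydes can enolise before the aryl adds.
   Fallback: stop protecting the labile centre and use it. Oxidise the carbinol to the 1,2,2-triarylethanone, which racemises freely at C3, and set C3 and the carbinol together by Noyori Ru–TsDPEN transfer hydrogenation under dynamic kinetic resolution. Then pivaloylate and cyclise as before.

3. **Step 26 (also 13, 19): quinone-methide ring closure.** The quinone methide can tautomerise to the triarylethylene (losing C3–H), or the pivalate can migrate to the ortho phenoxide.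
   Fallback: close the ring without a quinone methide. Carry the ring oxygen under an orthogonal group (e.g. MOM or allyl), set the carbinol by oxidation and CBS reduction, unmask that one phenol and cyclise by invertive Mitsunobu etherification (SN2). Remove the silyl groups afterwards.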